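## Structural features

Artelasticin is a flavone: a 4H-chromen-4-one (benzo ring A fused to pyranone ring C) that carries a 2,4-dihydroxyphenyl ring B on C2 through the single C2–C1' bond. Ring A is fully substituted, with hydroxyls on C5 and C7 and 3-methylbut-2-enyl (prenyl) chains on C6 and C8. A third prenyl chain sits on C3 of ring C, between the C4 carbonyl and the ortho-hydroxylated ring B. There is no stereocentre, and each side-chain alkene ends in a gem-dimethyl group, so no alkene geometry has to be controlled. The fragile elements are the prenyl groups next to phenols (5-OH/6-prenyl, 7-OH between two prenyls, 2'-OH facing the C3 prenyl): acid converts them into 2,2-dimethylchromans, and the electron-rich tetraphenol is sensitive to oxidation under base. The real difficulty is regiochemical: three C-prenyl groups must be placed on C3, C6 and C8 without O-prenylation, SN2' (reverse) prenylation or acid-induced cyclisation during a late deprotection. The key step uses the fact that all three chains end in the same CH=C(CH3)2 unit, so the three C2''=C3'' bonds can be made at once by cross-metathesis of robust allyl groups on C3, C6 and C8 with three molecules of one olefin. The allyl groups can be delivered with unambiguous regiochemistry: to C6 and C8 by sigmatropic O-to-C migration, and to C3 through the α-carbon of an aryl ketone.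

## Logic of the disconnections

**14 to 12 and 13.** The three side-chain double bonds C2''=C3'' (chains on C3, C6 and C8) are cut. The three termini are identical, and a terminal allyl group, unlike a prenyl group, is indifferent to the acid and heat used earlier. The gain is that all three chains become the same three-carbon unit, which 5 can deliver. The forward step consumes three molecules of 13, one per chain. It must run to completion at three sites of an unprotected tetraphenol without moving any double bond into conjugation.

**12 to 11.** The two acetal O–CH2 bonds on the ring-B oxygens are restored. This places the only acidic deprotection of the route before any prenyl group exists. The gain is a ring B that is inert to base and heat in the preceding steps. The forward step needs acid that cleaves aryl acetals but does not add a phenol across a terminal alkene.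

**11 to 10.** The C6–CH2 and C8–CH2 bonds are cut and the two allyl groups are returned to O5 and O7. C-Allylation of ring A is thereby reduced to O-allylation. The forward step requires both [3,3] shifts to end on C6 and C8 whatever their order, and the heat must leave the acetals and the C3 allyl group untouched.

**10 to 8 through 9.** The O1–C2 bond is cut first (giving 9), then the bond between the allyl-bearing carbon (C3 of 10) and the ring-B carbonyl carbon (C2 of 10). This acyl transfer brings C3 in with its allyl group already attached, so the finished heterocycle never has to be alkylated. Ring C and the link to ring B are reduced to an ester. The forward step demands that the enolate of an α-branched, di-ortho-substituted ketone attacks the ester, and that only the ring-A hydroxyl closes the ring, which is why the ring-B oxygens stay protected until then.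

**8 to 7 and 3.** The ester C(=O)–O bond is cut. The gain is two fragments of similar size, one for rings A/C and one for ring B. The forward step must acylate a chelated, hindered phenol without acid, since 3 carries acetals.

**7 to 6 and 5.** The Cα–CH2 bond next to the ketone is cut. The methyl ketone is the only carbon acid in 6, so this is the simplest way to put the future C3 substituent in place. The forward step must stop at monoalkylation and must not O-alkylate the free phenol.

**6 to 4 and 5.** Two O–CH2 bonds are cut. The allyl ethers serve both as protecting groups and as the source of the C6 and C8 allyl groups. The forward step relies on the hydrogen-bonded ortho hydroxyl staying unreacted.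

**3 to 1 through 2.** The two aryl acetal O–CH2 bonds and the ester O–CH2 bond of 2 are cut. The forward step must protect the chelated 2-OH completely and then hydrolyse only the acyl acetal.

## Other disconnections considered

Alternative 1: The cut goes through ring A (C4a–C8a, C5–C6 and C8–C8a), which would be built by a Danheiser benzannulation.
- Forward key step: 2,4-diprenyl-3-(triisopropylsilyloxy)cyclobut-2-en-1-one A1 would be heated with (triisopropylsilyloxy)ethyne A2. A 4π ring opening, [2+2] cycloaddition to the alkyne, a second 4π opening and 6π electrocyclisation would give 2,4-diprenyl-3,5-bis(triisopropylsilyloxy)phenol A3.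
- In its favour: the positions of both ring-A prenyl groups follow from the connectivity of A1. The hydroxyl that is to become O1 is distinguished from the two silylated ones without selective protection. The silyl groups could later be removed with fluoride instead of acid.
- Against it here: A1 is itself a multistep target. The ketene intermediates carry two trisubstituted alkenes that could trap them intramolecularly ([2+2] or ene reaction). A3 still lacks ring C, ring B and the C3 prenyl group, so an acylation at the free CH and a pyranone annulation would have to follow on an acid-sensitive prenylated phenol.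
- Comparison: on structure it is the equal of the chosen plan in fixing C6 and C8 and is better in differentiating the three ring-A oxygens. On mechanism both key steps are neutral, but the pericyclic cascade needs much higher temperature with the prenyl groups present, whereas the metathesis makes them last at 40 °C. On step economy it is clearly worse, because its key step builds a benzene ring that 4 supplies ready-made.

Alternative 2: The cut removes ring C at C4–C4a and O1–C2.
- Forward key step: 2,4-diprenylbenzene-1,3,5-triol A4 and ethyl 2-[2,4-bis(methoxymethoxy)benzoyl]-5-methylhex-4-enoate A5 would be heated briefly without acid (Mentzer pyrone synthesis). C-Acylation at the only free ring position, attack of a flanking hydroxyl on the aryl ketone and twofold condensation would give 5,7-dihydroxy-2-[2,4-bis(methoxymethoxy)phenyl]-3,6,8-triprenylchromen-4-one A6.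
- In its favour: it is the most convergent plan. A4 is symmetric, so only one chromone can form; all three prenyl groups arrive in the two components; two bonds and a ring are made in one step.
- Against it here: the twofold C-prenylation needed for A4 is poorly selective (O-, mono-, tri- and geminal alkylation compete). α-Branched β-keto esters such as A5 are sluggish in this condensation. The temperature needed (about 200 °C or more) invites chroman formation from the ortho-prenyl phenols. A6 must still lose two acetals under acid with three prenyl groups and their neighbouring hydroxyls in place.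
- Comparison: on step economy it is better than the chosen plan (roughly half the steps). On structure it is its equal, since ring closure is regiochemically unambiguous. On mechanism it is weaker, because both its hot step and its acidic step act on prenyl groups, whereas the chosen plan exposes only allyl groups to heat and acid.

Alternative 3: The cut goes through ring B (C1'–C2' and C5'–C6'), which would be grown on a chromone bearing an alkyne on C2.
- Forward key step: 2-ethynyl-5,7-bis(methoxymethoxy)-3,6,8-triprenylchromen-4-one A7 and 1-methoxy-1,3-bis(trimethylsilyloxy)buta-1,3-diene A8 would combine in a [4+2] cycloaddition, the unsubstituted diene terminus bonding to the terminal alkyne carbon. Elimination of the methoxy group and desilylation on work-up would give 2-(2,4-dihydroxyphenyl)-5,7-bis(methoxymethoxy)-3,6,8-triprenylchromen-4-one A9.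
- In its favour: the 2',4'-dioxygenation pattern follows from the polarity match of A8 and A7. Ring B is born unprotected. The same alkyne could serve other ring-B patterns.
- Against it here: A7 is far from commercial materials and already contains all three prenyl groups. The C3 prenyl group crowds the dienophile. The silyl ketene acetal end of A8 may add in a conjugate (Mukaiyama–Michael) manner without closing the ring. A9 still carries the two ring-A acetals, whose acidic removal next to the C6 and C8 prenyl groups is the operation most likely to end in chromans.
- Comparison: on structure it is the equal of the chosen plan in regiocontrol of ring B and better in needing no ring-B protecting group. On mechanism it is a thermal pericyclic step against a catalytic one, with no stereochemical issue in either. On step economy it is worse, since ring B is available as 1 and the chosen plan makes the prenyl termini after, not before, the last deprotection.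

Key step: step 8

Assumption: the four phenols of 12 stay free in step 8 (1,4-benzoquinone and a little THF are added), so that no deprotection follows the metathesis; one molecule of 13 reacts at each of the three allyl groups, three in all.

In the names below, allyl = prop-2-enyl and prenyl = 3-methylbut-2-enyl.

## Route

**Step 1**
Reactants: 1 2,4-dihydroxybenzoic acid
Product: 3 2,4-bis(methoxymethoxy)benzoic acid, via methoxymethyl ester 2 (not isolated)
Conditions: MOMCl (3.6 equiv), iPr2NEt (5 equiv), DMF, 0 → 45 °C; aqueous wash; then NaOH (2 M aq), MeOH/THF, rt; cold 1 M HCl to pH 4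
Reagents that add atoms: chloromethyl methyl ether, COCCl; sodium hydroxide, [Na+].[OH-]
Why: O-alkylation of the carboxylate and both phenoxides gives 2 (the chelated 2-OH needs the excess reagent and gentle warming); the acyl acetal of 2 is far more labile to hydroxide than the two aryl acetals, so saponification should free only the acid, and brief cold acidification should leave the aryl acetals intact.

**Step 2**
Reactants: 4 2,4,6-trihydroxyacetophenone; 5 allyl bromide
Product: 6 1-[2-hydroxy-4,6-bis(allyloxy)phenyl]ethanone
Conditions: 5 (2.1 equiv), K2CO3 (2.2 equiv), acetone, reflux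
Reagents that add atoms: none
Why: Williamson etherification with two molecules of 5; the 4-OH and one of the two equivalent ortho hydroxyls are alkylated, while the last hydroxyl is hydrogen-bonded to the acetyl carbonyl, is the least nucleophilic and should remain free with about two equivalents of 5; K2CO3 in acetone favours O- over ring C-alkylation.

**Step 3**
Reactants: 6 1-[2-hydroxy-4,6-bis(allyloxy)phenyl]ethanone; 5 allyl bromide
Product: 7 1-[2-hydroxy-4,6-bis(allyloxy)phenyl]pent-4-en-1-one
Conditions: LiN(iPr)2 (2.3 equiv), THF, −78 → −30 °C; then 5 (1.05 equiv), −78 → 0 °C; aq NH4Cl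
Reagents that add atoms: none
Why: Alkylation of a ketone dianion; two equivalents of base give the lithium phenoxide–lithium enolate, whose enolate carbon is by far the more nucleophilic site (the phenoxide is tied up by chelation), so one equivalent of the reactive allylic halide should give C-monoallylation; low temperature limits proton exchange and a second alkylation.

**Step 4**
Reactants: 7 1-[2-hydroxy-4,6-bis(allyloxy)phenyl]pent-4-en-1-one; 3 2,4-bis(methoxymethoxy)benzoic acid
Product: 8 3,5-bis(allyloxy)-2-(pent-4-enoyl)phenyl 2,4-bis(methoxymethoxy)benzoate
Conditions: EDC·HCl (1.5 equiv), DMAP (0.3 equiv), CH2Cl2, 0 °C → rt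
Reagents that add atoms: none
Why: Carbodiimide/DMAP (Steglich-type) esterification through the N-acylpyridinium ion acylates the only free phenol under neutral conditions that the acetals and allyl groups tolerate; no acid chloride and therefore no HCl is involved.

**Step 5**
Reactants: 8 3,5-bis(allyloxy)-2-(pent-4-enoyl)phenyl 2,4-bis(methoxymethoxy)benzoate
Product: 10 3-allyl-5,7-bis(allyloxy)-2-[2,4-bis(methoxymethoxy)phenyl]chromen-4-one, via allyl diketone 9 (not isolated)
Conditions: LiN(SiMe3)2 (2.5 equiv), THF, −78 °C → rt; then AcOH, NaOAc, 100 °C
Reagents that add atoms: none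
Why: Baker–Venkataraman rearrangement: the enolate of the α-allyl ketone attacks the neighbouring aryl ester through a six-membered transition state and the adduct opens to the phenoxide of 9 (racemic at the allyl-bearing carbon, which becomes sp2 in 10); in hot buffered acetic acid the ring-A phenol adds to the ring-B carbonyl and the hemiketal loses water. The buffer is meant to keep the ring-B acetals on until ring C is closed, so the 2'-oxygen cannot compete; later partial loss of these acetals would be harmless because step 7 removes them.

**Step 6**
Reactants: 10 3-allyl-5,7-bis(allyloxy)-2-[2,4-bis(methoxymethoxy)phenyl]chromen-4-one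
Product: 11 3,6,8-triallyl-5,7-dihydroxy-2-[2,4-bis(methoxymethoxy)phenyl]chromen-4-one
Conditions: PhNEt2, 200 °C, sealed tube, argon
Reagents that add atoms: none
Why: Twofold aromatic Claisen rearrangement ([3,3] shift, then enolisation): the 7-O-allyl group migrates to C8 or C6 and the 5-O-allyl group to C6 or, if C6 is already occupied, onward by a Cope shift to the para position C8, so every pathway converges on the 6,8-diallyl-5,7-diol. The C3 allyl group and the acetals are spectators under these neutral thermal conditions.

**Step 7**
Reactants: 11 3,6,8-triallyl-5,7-dihydroxy-2-[2,4-bis(methoxymethoxy)phenyl]chromen-4-one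
Product: 12 3,6,8-triallyl-5,7-dihydroxy-2-(2,4-dihydroxyphenyl)chromen-4-one
Conditions: HCl (1.25 M in MeOH), THF, 45 °C
Reagents that add atoms: none
Why: Acid-catalysed acetal exchange with methanol removes both methoxymethyl groups as dimethoxymethane; terminal allyl groups next to phenols should not cyclise under such mild acid, because no tertiary cation is available, which is the reason for deprotecting before the prenyl termini exist.

**Step 8**
Reactants: 12 3,6,8-triallyl-5,7-dihydroxy-2-(2,4-dihydroxyphenyl)chromen-4-one; 13 2-methylbut-2-ene
Product: 14 artelasticin (3,6,8-triprenyl-5,7-dihydroxy-2-(2,4-dihydroxyphenyl)chromen-4-one)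
Conditions: 13 (100 equiv), second-generation Grubbs catalyst (H2IMes)(PCy3)Cl2Ru=CHPh (10 mol%, two portions), 1,4-benzoquinone (20 mol%), CH2Cl2 with a little THF, sealed tube, 40 °C
Reagents that add atoms: 2-methylbut-2-ene, CC=C(C)C
Why: Olefin cross-metathesis by the metal carbene/metallacyclobutane mechanism, run at three sites of one substrate: after phosphine loss the ruthenium benzylidene is turned by 13 into isopropylidene and ethylidene carbenes, each terminal allyl alkene of 12 passes through [2+2] cycloaddition to a ruthenacyclobutane and cycloreversion, its chain end is capped with C(CH3)2, and its CH2 terminus leaves joined to the CH3CH half of 13 as propene. The balanced equation is 12 + 3 × 13 → 14 + 3 propene, so one molecule of 13 is consumed per allyl group and all nine carbons of the three new C(CH3)2 ends come from 13, which is therefore charged in large excess as reactant, reagent and co-solvent. The closest known reaction type is the conversion of ortho-allylphenols and other allylarenes into prenylarenes with 13 and this same second-generation catalyst, which tolerates free phenols and aryl ketones. No ring is closed and no stereocentre is formed, and the new alkenes carry two identical methyl groups, so there is no E/Z question. The selectivity needed is complete threefold conversion: the terminal allyl groups are the most reactive alkenes present, the trisubstituted prenyl products are poor metathesis substrates and accumulate, and crotyl chains (from ethylidene transfer) or homodimers are still 1,2-disubstituted alkenes that re-enter the cycle and are funnelled to prenyl by the excess of 13. Ring-closing metathesis cannot compete, because the C6 and C8 allyl groups are meta to each other and the C3 allyl group is remote from both. Migration of an allyl double bond into conjugation with the arene, caused by ruthenium hydrides from catalyst decay, should be suppressed by 1,4-benzoquinone, the low temperature and portionwise catalyst addition. Because the phenols are already free, 14 is reached with no further operation near the acid-sensitive prenyl groups.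

## Compound list

1 | 2,4-dihydroxybenzoic acid | O=C(O)c1ccc(O)cc1O | starting material
2 | methoxymethyl 2,4-bis(methoxymethoxy)benzoate | COCOC(=O)c1ccc(OCOC)cc1OCOC | intermediate (not isolated)
3 | 2,4-bis(methoxymethoxy)benzoic acid | COCOc1ccc(C(=O)O)c(OCOC)c1 | intermediate
4 | 2,4,6-trihydroxyacetophenone | CC(=O)c1c(O)cc(O)cc1O | starting material
5 | allyl bromide | C=CCBr | starting material
6 | 1-[2-hydroxy-4,6-bis(allyloxy)phenyl]ethanone | CC(=O)c1c(O)cc(OCC=C)cc1OCC=C | intermediate
7 | 1-[2-hydroxy-4,6-bis(allyloxy)phenyl]pent-4-en-1-one | C=CCCC(=O)c1c(O)cc(OCC=C)cc1OCC=C | intermediate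
8 | 3,5-bis(allyloxy)-2-(pent-4-enoyl)phenyl 2,4-bis(methoxymethoxy)benzoate | C=CCCC(=O)c1c(OC(=O)c2ccc(OCOC)cc2OCOC)cc(OCC=C)cc1OCC=C | intermediate
9 | 2-allyl-1-[2,4-bis(methoxymethoxy)phenyl]-3-[2-hydroxy-4,6-bis(allyloxy)phenyl]propane-1,3-dione (racemic) | C=CCC(C(=O)c1ccc(OCOC)cc1OCOC)C(=O)c1c(O)cc(OCC=C)cc1OCC=C | intermediate (not isolated)
10 | 3-allyl-5,7-bis(allyloxy)-2-[2,4-bis(methoxymethoxy)phenyl]chromen-4-one | C=CCOc1cc(OCC=C)c2c(=O)c(CC=C)c(-c3ccc(OCOC)cc3OCOC)oc2c1 | intermediate
11 | 3,6,8-triallyl-5,7-dihydroxy-2-[2,4-bis(methoxymethoxy)phenyl]chromen-4-one | C=CCc1c(O)c(CC=C)c2oc(-c3ccc(OCOC)cc3OCOC)c(CC=C)c(=O)c2c1O | intermediate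
12 | 3,6,8-triallyl-5,7-dihydroxy-2-(2,4-dihydroxyphenyl)chromen-4-one | C=CCc1c(O)c(CC=C)c2oc(-c3ccc(O)cc3O)c(CC=C)c(=O)c2c1O | intermediate
13 | 2-methylbut-2-ene | CC=C(C)C | starting material
14 | artelasticin, 5,7-dihydroxy-2-(2,4-dihydroxyphenyl)-3,6,8-triprenylchromen-4-one | CC(C)=CCc1c(O)c(CC=C(C)C)c2oc(-c3ccc(O)cc3O)c(CC=C(C)C)c(=O)c2c1O | target

## Step count and least certain steps

Total step count: 8. Longest linear sequence: 7 steps (steps 2 to 8, from 4); step 1 is a one-step branch from 1.

**Step 8 (key step).** The reaction may stall after one or two sites as the catalyst decays, since the tetraphenol can bind ruthenium and is only moderately soluble in the non-polar medium. Unreacted allyl groups may then isomerise into conjugation with the arene, after which metathesis would shorten the chain. Fallback, from 12 back to 14: 12 would be peracetylated (Ac2O, pyridine, DMAP cat.) to 3,6,8-triallyl-5,7-diacetoxy-2-(2,4-diacetoxyphenyl)chromen-4-one F1. Cross-metathesis of this non-coordinating, CH2Cl2-soluble ester with 13 (again three molecules consumed) and the same catalyst would give 5,7-diacetoxy-2-(2,4-diacetoxyphenyl)-3,6,8-triprenylchromen-4-one F2. Methanolysis (K2CO3 cat., MeOH, 0 °C, argon) would then release 14 under base, with no acid near the prenyl groups.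

**Step 3.** A second alkylation may occur after proton transfer between the monoallylated enolate and unreacted dianion, or the lithium phenoxide may be O-allylated; both are favoured by poor solubility of the dilithium species. Fallback, from 6 back to 7: the chelated phenol would first be masked (NaH, MOMCl, DMF) as 1-[4,6-bis(allyloxy)-2-(methoxymethoxy)phenyl]ethanone F3. Its simple lithium enolate (LiN(iPr)2, 1.1 equiv, THF, −78 °C) would be allylated with 5 to 1-[4,6-bis(allyloxy)-2-(methoxymethoxy)phenyl]pent-4-en-1-one F4. Brief HCl/MeOH at rt would remove the single acetal and return 7.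

**Step 5.** Acyl transfer by the α-branched, doubly ortho-substituted enolate may be slow, so that cleavage of the aryl ester back to 7 and 3 takes over; in the acid stage, dehydration of the hemiketal may be incomplete. Fallback, from 6 and 3 back to 9: the acyl transfer would be run before the branch is introduced. 6 would be esterified with 3 (EDC·HCl, DMAP) to 2-acetyl-3,5-bis(allyloxy)phenyl 2,4-bis(methoxymethoxy)benzoate F5. Rearrangement (LiN(SiMe3)2, THF; cold AcOH quench) would give 1-[2,4-bis(methoxymethoxy)phenyl]-3-[2-hydroxy-4,6-bis(allyloxy)phenyl]propane-1,3-dione F6. Its doubly activated central carbon would be C-allylated once with 5 (K2CO3, acetone, rt) to 9, which is then cyclised to 10 under the acid stage of step 5.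

**Step 6.** The relay of the second allyl group may be incomplete when C6 is occupied first; the new phenols may add thermally to their ortho-allyl groups (dihydrobenzofuran formation); allyl ethers may be lost at 200 °C on an advanced intermediate. Fallback, from 7 back to 12: the Claisen rearrangement would be moved to the small ketone. 7 would be heated (PhNEt2, 190 °C) to give 1-(3,5-diallyl-2,4,6-trihydroxyphenyl)pent-4-en-1-one F7. Two hydroxyls would be protected (MOMCl, iPr2NEt; the chelated one stays free) to give 1-[3,5-diallyl-2-hydroxy-4,6-bis(methoxymethoxy)phenyl]pent-4-en-1-one F8. Esterification with 3 (EDC·HCl, DMAP) would give 4,6-diallyl-3,5-bis(methoxymethoxy)-2-(pent-4-enoyl)phenyl 2,4-bis(methoxymethoxy)benzoate F9. Acyl transfer (LiN(SiMe3)2, THF) would give, without isolation, 2-allyl-3-[3,5-diallyl-2-hydroxy-4,6-bis(methoxymethoxy)phenyl]-1-[2,4-bis(methoxymethoxy)phenyl]propane-1,3-dione F10. Cyclodehydration (AcOH, NaOAc, 100 °C) would give 3,6,8-triallyl-5,7-bis(methoxymethoxy)-2-[2,4-bis(methoxymethoxy)phenyl]chromen-4-one F11. HCl/MeOH would then remove all four acetals and give 12, from which step 8 follows.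

## Further compounds

F1 | step 8 | 3,6,8-triallyl-5,7-diacetoxy-2-(2,4-diacetoxyphenyl)chromen-4-one | C=CCc1c(OC(C)=O)c(CC=C)c2oc(-c3ccc(OC(C)=O)cc3OC(C)=O)c(CC=C)c(=O)c2c1OC(C)=O
F2 | step 8 | 5,7-diacetoxy-2-(2,4-diacetoxyphenyl)-3,6,8-triprenylchromen-4-one | CC(C)=CCc1c(OC(C)=O)c(CC=C(C)C)c2oc(-c3ccc(OC(C)=O)cc3OC(C)=O)c(CC=C(C)C)c(=O)c2c1OC(C)=O
F3 | step 3 | 1-[4,6-bis(allyloxy)-2-(methoxymethoxy)phenyl]ethanone | CC(=O)c1c(OCOC)cc(OCC=C)cc1OCC=C
F4 | step 3 | 1-[4,6-bis(allyloxy)-2-(methoxymethoxy)phenyl]pent-4-en-1-one | C=CCCC(=O)c1c(OCOC)cc(OCC=C)cc1OCC=C
F5 | step 5 | 2-acetyl-3,5-bis(allyloxy)phenyl 2,4-bis(methoxymethoxy)benzoate | CC(=O)c1c(OC(=O)c2ccc(OCOC)cc2OCOC)cc(OCC=C)cc1OCC=C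
F6 | step 5 | 1-[2,4-bis(methoxymethoxy)phenyl]-3-[2-hydroxy-4,6-bis(allyloxy)phenyl]propane-1,3-dione | O=C(CC(=O)c1c(O)cc(OCC=C)cc1OCC=C)c1ccc(OCOC)cc1OCOC
F7 | step 6 | 1-(3,5-diallyl-2,4,6-trihydroxyphenyl)pent-4-en-1-one | C=CCCC(=O)c1c(O)c(CC=C)c(O)c(CC=C)c1O
F8 | step 6 | 1-[3,5-diallyl-2-hydroxy-4,6-bis(methoxymethoxy)phenyl]pent-4-en-1-one | C=CCCC(=O)c1c(O)c(CC=C)c(OCOC)c(CC=C)c1OCOC
F9 | step 6 | 4,6-diallyl-3,5-bis(methoxymethoxy)-2-(pent-4-enoyl)phenyl 2,4-bis(methoxymethoxy)benzoate | C=CCCC(=O)c1c(OC(=O)c2ccc(OCOC)cc2OCOC)c(CC=C)c(OCOC)c(CC=C)c1OCOC
F10 | step 6 | 2-allyl-3-[3,5-diallyl-2-hydroxy-4,6-bis(methoxymethoxy)phenyl]-1-[2,4-bis(methoxymethoxy)phenyl]propane-1,3-dione (racemic) | C=CCC(C(=O)c1ccc(OCOC)cc1OCOC)C(=O)c1c(O)c(CC=C)c(OCOC)c(CC=C)c1OCOC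
F11 | step 6 | 3,6,8-triallyl-5,7-bis(methoxymethoxy)-2-[2,4-bis(methoxymethoxy)phenyl]chromen-4-one | C=CCc1c(OCOC)c(CC=C)c2oc(-c3ccc(OCOC)cc3OCOC)c(CC=C)c(=O)c2c1OCOC
A1 | alternative 1 | 2,4-diprenyl-3-(triisopropylsilyloxy)cyclobut-2-en-1-one (racemic) | CC(C)=CCC1C(=O)C(CC=C(C)C)=C1O[Si](C(C)C)(C(C)C)C(C)C
A2 | alternative 1 | (triisopropylsilyloxy)ethyne | C#CO[Si](C(C)C)(C(C)C)C(C)C
A3 | alternative 1 | 2,4-diprenyl-3,5-bis(triisopropylsilyloxy)phenol | Oc1cc(O[Si](C(C)C)(C(C)C)C(C)C)c(CC=C(C)C)c(O[Si](C(C)C)(C(C)C)C(C)C)c1CC=C(C)C
A4 | alternative 2 | 2,4-diprenylbenzene-1,3,5-triol | CC(C)=CCc1c(O)cc(O)c(CC=C(C)C)c1O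
A5 | alternative 2 | ethyl 2-[2,4-bis(methoxymethoxy)benzoyl]-5-methylhex-4-enoate (racemic) | CCOC(=O)C(CC=C(C)C)C(=O)c1ccc(OCOC)cc1OCOC
A6 | alternative 2 | 5,7-dihydroxy-2-[2,4-bis(methoxymethoxy)phenyl]-3,6,8-triprenylchromen-4-one | CC(C)=CCc1c(O)c(CC=C(C)C)c2oc(-c3ccc(OCOC)cc3OCOC)c(CC=C(C)C)c(=O)c2c1O
A7 | alternative 3 | 2-ethynyl-5,7-bis(methoxymethoxy)-3,6,8-triprenylchromen-4-one | C#Cc1oc2c(CC=C(C)C)c(OCOC)c(CC=C(C)C)c(OCOC)c2c(=O)c1CC=C(C)C
A8 | alternative 3 | 1-methoxy-1,3-bis(trimethylsilyloxy)buta-1,3-diene | COC(O[Si](C)(C)C)=CC(=C)O[Si](C)(C)C
A9 | alternative 3 | 2-(2,4-dihydroxyphenyl)-5,7-bis(methoxymethoxy)-3,6,8-triprenylchromen-4-one | CC(C)=CCc1c(OCOC)c(CC=C(C)C)c2oc(-c3ccc(O)cc3O)c(CC=C(C)C)c(=O)c2c1OCOC
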